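**Retrosynthetic overview**

- The Z-ylidene butenolide bond C11'=C12' is made last by a one-pot vinylogous Mukaiyama aldol/β-elimination between an α-alkylbutenolide (ε half, from (R)-α-ionone) and the C25 apo-aldehyde, itself a C15 Wittig salt plus the C10 dialdehyde.
- The β-ring comes from (1S,3R)-camphoric acid: its 1,2,2-trimethylcyclopentane supplies C1(Me2), C2–C4, C5(Me) and C6 (the tertiary carboxyl carbon). The quaternary carbon sets the C3–O centre through a cis-bridged γ-lactone (iodolactonisation) and is later erased.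
- Key event: acid-triggered Wagner–Meerwein ring enlargement, cyclopentane to cyclohexene. Enabling feature: in the β-ring, C6 lies between the quaternary C1 and the methyl-bearing C5 (the retron of a 1,2,2-trimethylcyclopentyl-carbinyl cation, i.e. the camphoric skeleton), and O3 is 1,3 to C5 so a lactone can bridge to C6.
- Ring order: cyclopentane (bought), temporary oxa-bridge, β-ring (ring enlargement); ε-ring bought; butenolide ring by palladium-catalysed carbonylative lactonisation; halves joined at C11'=C12'.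

Key step: step 9

Assumption and convention: (1S,3R)-(−)-camphoric acid, (R)-(+)-α-ionone, (2E,4E,6E)-2,7-dimethylocta-2,4,6-trienedial and 1,4-bis(trimethylsilyl)buta-1,3-diyne are taken as commercial; locants C1–C15 and primed locants follow carotenoid numbering (lactone carbonyl = C19').

**Route**

Step 1
Reactants: 1 (1S,3R)-camphoric acid
Product: 2 dimethyl (1S,3R)-1,2,2-trimethylcyclopentane-1,3-dicarboxylate
Conditions: MeI, K2CO3, DMF, rt
Reagents that add atoms: iodomethane CI
Why: Carboxylate O-alkylation (SN2 on MeI) esterifies even the hindered tertiary acid without touching either stereocentre.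

Step 2
Reactants: 2 dimethyl (1S,3R)-1,2,2-trimethylcyclopentane-1,3-dicarboxylate
Product: 3 (1R,3S)-3-(methoxycarbonyl)-2,2,3-trimethylcyclopentane-1-carboxylic acid
Conditions: KOH (1.1 equiv), MeOH/H2O, 40 °C; then dilute HCl
Reagents that add atoms: potassium hydroxide [K+].[OH-]
Why: Selective saponification, because the tertiary ester is shielded by its own and the adjacent quaternary carbon while the secondary ester is not.

Step 3
Reactants: 3 (1R,3S)-3-(methoxycarbonyl)-2,2,3-trimethylcyclopentane-1-carboxylic acid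
Product: 4 methyl (1S)-1,2,2-trimethylcyclopent-3-ene-1-carboxylate
Conditions: Pb(OAc)4, Cu(OAc)2 (cat.), pyridine, benzene, 80 °C
Reagents that add atoms: none
Why: Kochi oxidative decarboxylation, in which the secondary radical is oxidised by the copper salt and eliminates towards the only β-hydrogens (ring CH2, the other neighbour being quaternary), leaving the quaternary stereocentre untouched.

Step 4
Reactants: 4 methyl (1S)-1,2,2-trimethylcyclopent-3-ene-1-carboxylate
Product: 6 (1R,4S,6R)-6-iodo-4,5,5-trimethyl-2-oxabicyclo[2.2.1]heptan-3-one, via free carboxylic acid 5 (not isolated)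
Conditions: KOH, ethylene glycol/H2O, 130 °C; cool, buffer to pH 8 (CO2, NaHCO3); I2, KI, H2O/Et2O, 0 °C to rt, dark
Reagents that add atoms: potassium hydroxide [K+].[OH-]; iodine II
Why: Saponification then iodolactonisation, in which the carboxylate opens the iodonium ion anti at the alkene carbon remote from the gem-dimethyl group and the bridged γ-lactone can only close cis, so the quaternary centre fixes the configuration of the new C–O centre (future C3).

Step 5
Reactants: 6 (1R,4S,6R)-6-iodo-4,5,5-trimethyl-2-oxabicyclo[2.2.1]heptan-3-one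
Product: 7 (1S,4S)-4,5,5-trimethyl-2-oxabicyclo[2.2.1]heptan-3-one
Conditions: Bu3SnH, AIBN (cat.), benzene, 80 °C
Reagents that add atoms: none
Why: Radical-chain deiodination replaces the secondary C–I bond by C–H without affecting the lactone or its two stereocentres.

Step 6
Reactants: 7 (1S,4S)-4,5,5-trimethyl-2-oxabicyclo[2.2.1]heptan-3-one
Product: 8 (1S,4S)-4,5,5-trimethyl-2-oxabicyclo[2.2.1]heptan-3-ol (anomer mixture)
Conditions: i-Bu2AlH (1.1 equiv), CH2Cl2, −78 °C; Rochelle salt
Reagents that add atoms: none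
Why: Partial lactone reduction stops at the bridged lactol because the tetrahedral aluminate is stable at low temperature.

Step 7
Reactants: 8 (1S,4S)-4,5,5-trimethyl-2-oxabicyclo[2.2.1]heptan-3-ol; 9 1,4-bis(trimethylsilyl)buta-1,3-diyne
Product: 10 (1RS)-1-[(1S,4S)-4-hydroxy-1,2,2-trimethylcyclopentyl]-5-(trimethylsilyl)penta-2,4-diyn-1-ol
Conditions: 9 (3 equiv), MeLi·LiBr, THF, rt; then 8, −78 °C to 0 °C; aq. NH4Cl
Reagents that add atoms: none
Why: 1,2-Addition of a lithium acetylide (from mono-desilylation of the bis-silyl diyne) to the ring-opened hydroxy-aldehyde tautomer of the lactol, the new carbinol centre being formed as a mixture that is ionised in step 9.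

Step 8
Reactants: 10 (1RS)-1-[(1S,4S)-4-hydroxy-1,2,2-trimethylcyclopentyl]-5-(trimethylsilyl)penta-2,4-diyn-1-ol
Product: 12 (1RS,2E)-1-[(1S,4S)-4-hydroxy-1,2,2-trimethylcyclopentyl]pent-2-en-4-yn-1-ol, via silyl enyne diol 11 (not isolated)
Conditions: NaAlH2(OCH2CH2OMe)2, THF, 0 °C to rt; then MeOH, K2CO3, rt
Reagents that add atoms: none
Why: Hydroxyl-directed trans-hydroalumination reduces only the propargylic triple bond of the diynol to the E-alkene, and base-catalysed methanolysis then cleaves the alkynyl C–Si bond.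

Step 9
Reactants: 12 (1RS,2E)-1-[(1S,4S)-4-hydroxy-1,2,2-trimethylcyclopentyl]pent-2-en-4-yn-1-ol
Product: 14 (1R)-4-[(1E)-but-1-en-3-yn-1-yl]-3,5,5-trimethylcyclohex-3-en-1-ol, via bridged allylic ether 13 (not isolated)
Conditions: Tf2NH (10 mol %), 4 Å molecular sieves, CH2Cl2/(CF3)2CHOH 4:1, 0 °C to rt
Reagents that add atoms: none
Why: Triflimide ionises the neopentylic C6–O bond (the 2-oxabicyclo[2.2.1]heptane ether 13 formed by capture with the cis C3–OH re-ionises, so the oxa-bridge that carried the stereochemistry also serves as leaving group); in the enynyl-stabilised C6 cation the ring bond C5–C1 shifts so that C1 (the CMe2 carbon) moves from C5 to C6, giving the tertiary cyclohexyl cation at C5, which loses H6 to form the tetrasubstituted C5=C6 alkene conjugated with the (7E)-enyne. The closest known reaction type is the dehydrative Wagner–Meerwein (retropinacol) ring enlargement of cyclopentyl-carbinyl cations, as in the D-homo (uranediol) rearrangement of pregnan-20-yl cations, where the more substituted ring carbon migrates. The six-membered ring is not closed by cyclisation but made by this 1,2-alkyl shift (one-carbon ring enlargement), and no other ring is formed. No new stereocentre is created: C3 keeps the R configuration set in step 4, while the quaternary relay centre at C5 and the C6 carbinol centre are erased. The step needs migration of the tertiary C1 in preference to the C4 methylene or the C5 methyl, and proton loss from C6 rather than C4; the higher migratory aptitude of the fully substituted carbon together with relief of the vicinal quaternary–quaternary strain should secure the first, and conjugation with the enyne under reversible protonation the second. Water-free, non-nucleophilic conditions suppress Meyer–Schuster-type capture at the alkyne terminus.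

Step 10
Reactants: 14 (1R)-4-[(1E)-but-1-en-3-yn-1-yl]-3,5,5-trimethylcyclohex-3-en-1-ol
Product: 16 (2E,4E)-5-[(4R)-4-hydroxy-2,6,6-trimethylcyclohex-1-en-1-yl]-3-methylpenta-2,4-dien-1-ol, via alkenylalane 15 (not isolated)
Conditions: Me3Al (4 equiv), Cp2ZrCl2, CH2Cl2, 0 °C to rt; volatiles removed; n-BuLi, THF, −78 °C; (CH2O)n, to rt
Reagents that add atoms: trimethylaluminium C[Al](C)C; formaldehyde (as paraformaldehyde) C=O
Why: Zirconium-catalysed carboalumination (Negishi) adds Me–Al syn across the terminal alkyne with methyl on the internal carbon, and the derived alanate is hydroxymethylated with retention, which sets the 9E trisubstituted alkene.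

Step 11
Reactants: 16 (2E,4E)-5-[(4R)-4-hydroxy-2,6,6-trimethylcyclohex-1-en-1-yl]-3-methylpenta-2,4-dien-1-ol
Product: 17 [(2E,4E)-5-[(4R)-4-hydroxy-2,6,6-trimethylcyclohex-1-en-1-yl]-3-methylpenta-2,4-dien-1-yl]triphenylphosphonium bromide
Conditions: PPh3·HBr, MeOH, 0 °C to rt
Reagents that add atoms: triphenylphosphine hydrobromide [Br-].[PH+](c1ccccc1)(c1ccccc1)c1ccccc1
Why: Only the primary allylic alcohol ionises to the pentadienyl cation, which the phosphine captures at the unhindered terminus (classical C15 Wittig salt formation), the secondary non-allylic C3–OH being inert.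

Step 12
Reactants: 17 the C15 phosphonium bromide; 18 (2E,4E,6E)-2,7-dimethylocta-2,4,6-trienedial
Product: 19 (2E,4E,6E,8E,10E,12E)-13-[(4R)-4-hydroxy-2,6,6-trimethylcyclohex-1-en-1-yl]-2,7,11-trimethyltrideca-2,4,6,8,10,12-hexaenal
Conditions: 18 (3 equiv), NaOMe, CH2Cl2/MeOH, 0 °C to rt; then n-heptane, 90 °C
Reagents that add atoms: none
Why: Wittig olefination with excess dialdehyde should stop at the mono-adduct because the product aldehyde is more conjugated and less electrophilic, and heating equilibrates the new C11=C12 bond to E.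

Step 13
Reactants: 20 (3E)-4-[(1R)-2,6,6-trimethylcyclohex-2-en-1-yl]but-3-en-2-one ((R)-α-ionone)
Product: 21 4-[(1R)-2,6,6-trimethylcyclohex-2-en-1-yl]butan-2-one
Conditions: H2 (1 atm), RhCl(PPh3)3 (cat.), benzene, rt
Reagents that add atoms: none
Why: Homogeneous hydrogenation is selective for the disubstituted conjugated alkene over the hindered trisubstituted ring alkene and does not touch the ketone or the C6' centre.

Step 14
Reactants: 21 4-[(1R)-2,6,6-trimethylcyclohex-2-en-1-yl]butan-2-one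
Product: 25 6-[(1R)-2,6,6-trimethylcyclohex-2-en-1-yl]hex-2-yn-1-yl 2,2-dimethylpropanoate, via enol phosphate 22 (not isolated), via lithium acetylide 23 (not isolated), via lithium alkoxide 24 (not isolated)
Conditions: LiN(i-Pr)2 (1.1 equiv), THF, −78 °C; ClP(O)(OEt)2, to rt; LiN(i-Pr)2 (2.4 equiv), −78 °C to rt; (CH2O)n; t-BuCOCl, 0 °C to rt
Reagents that add atoms: formaldehyde (as paraformaldehyde) C=O; pivaloyl chloride CC(C)(C)C(Cl)=O
Why: Kinetic enolisation at the methyl group, enol phosphate formation and β-elimination give the terminal acetylide (methyl ketone to alkyne), which is hydroxymethylated and acylated in the same flask.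

Step 15
Reactants: 25 6-[(1R)-2,6,6-trimethylcyclohex-2-en-1-yl]hex-2-yn-1-yl 2,2-dimethylpropanoate
Product: 26 6-[(1R)-2,6,6-trimethyl-4-oxocyclohex-2-en-1-yl]hex-2-yn-1-yl 2,2-dimethylpropanoate
Conditions: CuI (cat.), t-BuOOH, MeCN, 50 °C
Reagents that add atoms: tert-butyl hydroperoxide CC(C)(C)OO
Why: Copper/peroxide allylic oxidation attacks the ring methylene attached to the CH end of the trisubstituted alkene (as in the oxidation of 5-ene steroids to 7-ketones), whose C–H bond is weaker than the propargylic ones.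

Step 16
Reactants: 26 6-[(1R)-2,6,6-trimethyl-4-oxocyclohex-2-en-1-yl]hex-2-yn-1-yl 2,2-dimethylpropanoate
Product: 27 6-[(1R,4R)-4-hydroxy-2,6,6-trimethylcyclohex-2-en-1-yl]hex-2-yn-1-yl 2,2-dimethylpropanoate
Conditions: (S)-2-methyl-CBS-oxazaborolidine (0.2 equiv), catecholborane, toluene, −78 °C; aq. NaOH
Reagents that add atoms: none
Why: Corey–Bakshi–Shibata 1,2-reduction under catalyst control (alkene side as the large group) should give the 3'R alcohol trans to the C6' chain, the substrate itself having little facial bias.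

Step 17
Reactants: 27 6-[(1R,4R)-4-hydroxy-2,6,6-trimethylcyclohex-2-en-1-yl]hex-2-yn-1-yl 2,2-dimethylpropanoate
Product: 29 (1R,4R)-4-[(3Z)-5-hydroxy-3-iodopent-3-en-1-yl]-3,5,5-trimethylcyclohex-2-en-1-ol, via cyclic alkenylaluminate 28 (not isolated)
Conditions: NaAlH2(OCH2CH2OMe)2 (5 equiv), THF, 0 °C to rt; then I2, −78 °C to 0 °C
Reagents that add atoms: iodine II
Why: The hydride cleaves the pivalate, the liberated propargylic alkoxide directs trans-hydroalumination with aluminium at the distal carbon, and iodinolysis with retention gives the Z-3-iodoallylic alcohol.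

Step 18
Reactants: 29 (1R,4R)-4-[(3Z)-5-hydroxy-3-iodopent-3-en-1-yl]-3,5,5-trimethylcyclohex-2-en-1-ol
Product: 30 3-{2-[(1R,4R)-4-hydroxy-2,6,6-trimethylcyclohex-2-en-1-yl]ethyl}furan-2(5H)-one
Conditions: PdCl2(PPh3)2 (cat.), CO (1 atm), K2CO3, THF, 40 °C
Reagents that add atoms: carbon monoxide [C-]#[O+]
Why: Palladium-catalysed carbonylative lactonisation of a Z-3-iodoallylic alcohol, in which the acylpalladium is trapped by the cis CH2OH to give the α-substituted butenolide faster than by the remote ring hydroxyl.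

Step 19
Reactants: 19 the C25 hydroxy aldehyde; 30 the hydroxy butenolide
Product: 34 (3R,3'R,6'R)-3,3'-bis(tert-butyldimethylsilyloxy)-7',8'-dihydro-β,ε-caroten-19',11'-olide (11'Z), via silylated aldehyde 31 (not isolated), via silyloxyfuran 32 (not isolated), via aldol adduct 33 (not isolated)
Conditions: TBSOTf (5 equiv), i-Pr2NEt, CH2Cl2, 0 °C, then −78 °C to rt; then DBU, rt
Reagents that add atoms: tert-butyldimethylsilyl trifluoromethanesulfonate CC(C)(C)[Si](C)(C)OS(=O)(=O)C(F)(F)F
Why: One-pot vinylogous Mukaiyama aldol of the in situ 2-silyloxyfuran at its C5 with the silyl-activated aldehyde, followed by base-induced β-elimination of silanolate, which should give the thermodynamically preferred Z-ylidene butenolide while both free hydroxyls are silylated in the same flask.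

Step 20
Reactants: 34 the bis-silyl ether
Product: 35 CNP0242041.1, (3R,3'R,6'R)-3,3'-dihydroxy-7',8'-dihydro-β,ε-caroten-19',11'-olide (11'Z)
Conditions: HF·pyridine, pyridine, THF, 0 °C to rt
Reagents that add atoms: none
Why: Buffered fluoride desilylation removes both secondary silyl ethers without opening the butenolide or isomerising the polyene.

**Compound list**

1 | (1S,3R)-camphoric acid | OC(=O)[C@@]1(C)CC[C@@H](C(O)=O)C1(C)C | starting material
2 | dimethyl (1S,3R)-1,2,2-trimethylcyclopentane-1,3-dicarboxylate | COC(=O)[C@@]1(C)CC[C@@H](C(=O)OC)C1(C)C | intermediate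
3 | (1R,3S)-3-(methoxycarbonyl)-2,2,3-trimethylcyclopentane-1-carboxylic acid | COC(=O)[C@@]1(C)CC[C@@H](C(O)=O)C1(C)C | intermediate
4 | methyl (1S)-1,2,2-trimethylcyclopent-3-ene-1-carboxylate | COC(=O)[C@@]1(C)CC=CC1(C)C | intermediate
5 | (1S)-1,2,2-trimethylcyclopent-3-ene-1-carboxylic acid (formed as potassium salt) | OC(=O)[C@@]1(C)CC=CC1(C)C | intermediate
6 | (1R,4S,6R)-6-iodo-4,5,5-trimethyl-2-oxabicyclo[2.2.1]heptan-3-one | O=C1O[C@@H]2C[C@@]1(C)C(C)(C)[C@H]2I | intermediate
7 | (1S,4S)-4,5,5-trimethyl-2-oxabicyclo[2.2.1]heptan-3-one | O=C1O[C@@H]2C[C@@]1(C)C(C)(C)C2 | intermediate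
8 | (1S,4S)-4,5,5-trimethyl-2-oxabicyclo[2.2.1]heptan-3-ol (anomers) | OC1O[C@@H]2C[C@@]1(C)C(C)(C)C2 | intermediate
9 | 1,4-bis(trimethylsilyl)buta-1,3-diyne | C[Si](C)(C)C#CC#C[Si](C)(C)C | starting material
10 | (1RS)-1-[(1S,4S)-4-hydroxy-1,2,2-trimethylcyclopentyl]-5-(trimethylsilyl)penta-2,4-diyn-1-ol | C[Si](C)(C)C#CC#CC(O)[C@@]1(C)C[C@@H](O)CC1(C)C | intermediate
11 | (1RS,2E)-1-[(1S,4S)-4-hydroxy-1,2,2-trimethylcyclopentyl]-5-(trimethylsilyl)pent-2-en-4-yn-1-ol | C[Si](C)(C)C#C/C=C/C(O)[C@@]1(C)C[C@@H](O)CC1(C)C | intermediate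
12 | (1RS,2E)-1-[(1S,4S)-4-hydroxy-1,2,2-trimethylcyclopentyl]pent-2-en-4-yn-1-ol | C#C/C=C/C(O)[C@@]1(C)C[C@@H](O)CC1(C)C | intermediate
13 | (1S,4S)-3-[(1E)-but-1-en-3-yn-1-yl]-4,5,5-trimethyl-2-oxabicyclo[2.2.1]heptane (C3 epimers) | C#C/C=C/C1O[C@@H]2C[C@@]1(C)C(C)(C)C2 | intermediate
14 | (1R)-4-[(1E)-but-1-en-3-yn-1-yl]-3,5,5-trimethylcyclohex-3-en-1-ol | C#C/C=C/C1=C(C)C[C@@H](O)CC1(C)C | intermediate
15 | dimethylalanyl dienyl alane of 14 (O-aluminated; Al trans to C8) | C[Al](C)/C=C(C)/C=C/C1=C(C)C[C@@H](O[Al](C)C)CC1(C)C | intermediate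
16 | (2E,4E)-5-[(4R)-4-hydroxy-2,6,6-trimethylcyclohex-1-en-1-yl]-3-methylpenta-2,4-dien-1-ol | OC/C=C(C)/C=C/C1=C(C)C[C@@H](O)CC1(C)C | intermediate
17 | [(2E,4E)-5-[(4R)-4-hydroxy-2,6,6-trimethylcyclohex-1-en-1-yl]-3-methylpenta-2,4-dien-1-yl]triphenylphosphonium bromide | [Br-].c1ccccc1[P+](c1ccccc1)(c1ccccc1)C/C=C(C)/C=C/C1=C(C)C[C@@H](O)CC1(C)C | intermediate
18 | (2E,4E,6E)-2,7-dimethylocta-2,4,6-trienedial | O=C/C(C)=C/C=C/C=C(C)/C=O | starting material
19 | (3R)-3-hydroxy-12'-apo-β-caroten-12'-al (all-E C25 aldehyde) | O=C/C(C)=C/C=C/C=C(C)/C=C/C=C(C)/C=C/C1=C(C)C[C@@H](O)CC1(C)C | intermediate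
20 | (R)-α-ionone | CC1=CCCC(C)(C)[C@H]1/C=C/C(C)=O | starting material
21 | 4-[(1R)-2,6,6-trimethylcyclohex-2-en-1-yl]butan-2-one | CC1=CCCC(C)(C)[C@H]1CCC(C)=O | intermediate
22 | diethyl 4-[(1R)-2,6,6-trimethylcyclohex-2-en-1-yl]but-1-en-2-yl phosphate | CC1=CCCC(C)(C)[C@H]1CCC(=C)OP(=O)(OCC)OCC | intermediate
23 | lithium acetylide of (6R)-6-(but-3-yn-1-yl)-1,5,5-trimethylcyclohexene | CC1=CCCC(C)(C)[C@H]1CCC#C[Li] | intermediate
24 | lithium 6-[(1R)-2,6,6-trimethylcyclohex-2-en-1-yl]hex-2-yn-1-olate | CC1=CCCC(C)(C)[C@H]1CCC#CCO[Li] | intermediate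
25 | 6-[(1R)-2,6,6-trimethylcyclohex-2-en-1-yl]hex-2-yn-1-yl 2,2-dimethylpropanoate | CC1=CCCC(C)(C)[C@H]1CCC#CCOC(=O)C(C)(C)C | intermediate
26 | 6-[(1R)-2,6,6-trimethyl-4-oxocyclohex-2-en-1-yl]hex-2-yn-1-yl 2,2-dimethylpropanoate | CC1=CC(=O)CC(C)(C)[C@H]1CCC#CCOC(=O)C(C)(C)C | intermediate
27 | 6-[(1R,4R)-4-hydroxy-2,6,6-trimethylcyclohex-2-en-1-yl]hex-2-yn-1-yl 2,2-dimethylpropanoate | CC1=C[C@H](O)CC(C)(C)[C@H]1CCC#CCOC(=O)C(C)(C)C | intermediate
28 | sodium cyclic alkenylaluminate (2,5-dihydro-1,2-oxaluminole; ring hydroxyl drawn protonated) | [Na+].CC1=C[C@H](O)CC(C)(C)[C@H]1CCC1=CCO[Al-]1(OCCOC)OCCOC | intermediate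
29 | (1R,4R)-4-[(3Z)-5-hydroxy-3-iodopent-3-en-1-yl]-3,5,5-trimethylcyclohex-2-en-1-ol | CC1=C[C@H](O)CC(C)(C)[C@H]1CC/C(I)=C/CO | intermediate
30 | 3-{2-[(1R,4R)-4-hydroxy-2,6,6-trimethylcyclohex-2-en-1-yl]ethyl}furan-2(5H)-one | CC1=C[C@H](O)CC(C)(C)[C@H]1CCC1=CCOC1=O | intermediate
31 | tert-butyldimethylsilyl ether of 19 | O=C/C(C)=C/C=C/C=C(C)/C=C/C=C(C)/C=C/C1=C(C)C[C@@H](O[Si](C)(C)C(C)(C)C)CC1(C)C | intermediate
32 | 2-(tert-butyldimethylsilyloxy)-3-{2-[(1R,4R)-4-(tert-butyldimethylsilyloxy)-2,6,6-trimethylcyclohex-2-en-1-yl]ethyl}furan | CC1=C[C@H](O[Si](C)(C)C(C)(C)C)CC(C)(C)[C@H]1CCc1ccoc1O[Si](C)(C)C(C)(C)C | intermediate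
33 | tris-silylated vinylogous aldol adduct (C11', C12' epimers) | CC1=C[C@H](O[Si](C)(C)C(C)(C)C)CC(C)(C)[C@H]1CCC1=CC(OC1=O)C(O[Si](C)(C)C(C)(C)C)/C(C)=C/C=C/C=C(C)/C=C/C=C(C)/C=C/C1=C(C)C[C@@H](O[Si](C)(C)C(C)(C)C)CC1(C)C | intermediate
34 | (3R,3'R,6'R)-3,3'-bis(tert-butyldimethylsilyloxy)-7',8'-dihydro-β,ε-caroten-19',11'-olide (11'Z) | CC1=C[C@H](O[Si](C)(C)C(C)(C)C)CC(C)(C)[C@H]1CCC1=C/C(=C/C(C)=C/C=C/C=C(C)/C=C/C=C(C)/C=C/C2=C(C)C[C@@H](O[Si](C)(C)C(C)(C)C)CC2(C)C)OC1=O | intermediate
35 | CNP0242041.1, (3R,3'R,6'R)-3,3'-dihydroxy-7',8'-dihydro-β,ε-caroten-19',11'-olide (11'Z) | CC1=C[C@H](O)CC(C)(C)[C@H]1CCC1=C/C(=C/C(C)=C/C=C/C=C(C)/C=C/C=C(C)/C=C/C2=C(C)C[C@@H](O)CC2(C)C)OC1=O | target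

**Step count and risks**

Total step count: 20. Longest linear sequence: 14 steps (steps 1–12, 19, 20); the ε branch is steps 13–18.

Steps most likely to fail:

1. Step 9. The enynyl-stabilised cation may rearrange slowly, so that shift of the ring methylene or the methyl group, capture at the alkyne terminus or oligomerisation of the product competes with the wanted shift. Fallback: enlarge the ring on a less stabilised cation before the diene exists, then build the diene by cross-coupling. It sets out from 8: lithium (trimethylsilyl)acetylide adds to give 1-[(1S,4S)-4-hydroxy-1,2,2-trimethylcyclopentyl]-3-(trimethylsilyl)prop-2-yn-1-ol F1; ionisation of the propargylic hydroxyl (Tf2NH, hexafluoroisopropanol) gives by the same 1,2-shift and proton loss (1R)-3,5,5-trimethyl-4-[(trimethylsilyl)ethynyl]cyclohex-3-en-1-ol F2; K2CO3/MeOH gives (1R)-4-ethynyl-3,5,5-trimethylcyclohex-3-en-1-ol F3; hydrozirconation with Cp2Zr(H)Cl and iodinolysis give (1R)-4-[(E)-2-iodoethenyl]-3,5,5-trimethylcyclohex-3-en-1-ol F4; Sonogashira coupling with ethynyltrimethylsilane (PdCl2(PPh3)2, CuI, Et3N) gives (1R)-3,5,5-trimethyl-4-[(1E)-4-(trimethylsilyl)but-1-en-3-yn-1-yl]cyclohex-3-en-1-ol F5; K2CO3/MeOH returns to the route at 14.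

2. Step 4. The carboxylate may close at the alkene carbon next to the gem-dimethyl group (wrong regiochemistry), or hydrolysis of the hindered ester may stall. Fallback: install the oxygen by hydroboration and let both carbinol epimers converge on the lactone. It sets out from 4: 9-borabicyclo[3.3.1]nonane then NaOH/H2O2 places the hydroxyl at the ring carbon remote from the gem-dimethyl group, giving methyl (1S)-4-hydroxy-1,2,2-trimethylcyclopentane-1-carboxylate F6 as both epimers; saponification gives (1S)-4-hydroxy-1,2,2-trimethylcyclopentane-1-carboxylic acid F7; on acidification the cis acid lactonises with retention, and the trans acid, separated by extraction, is closed with inversion under Mitsunobu conditions (PPh3, DIAD); both return to the route at 7.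

3. Step 15. Hydrogen abstraction at the propargylic positions or at the tertiary ring C–H may compete with the ring methylene, giving over-oxidised mixtures. Fallback: oxidise the ring before any alkyne is present, with the ketone masked. It sets out from 21: ethylene glycol/pyridinium tosylate gives 2-methyl-2-{2-[(1R)-2,6,6-trimethylcyclohex-2-en-1-yl]ethyl}-1,3-dioxolane F8; CuI/t-BuOOH gives (4R)-3,5,5-trimethyl-4-[2-(2-methyl-1,3-dioxolan-2-yl)ethyl]cyclohex-2-en-1-one F9; CBS reduction as in step 16 gives (1R,4R)-3,5,5-trimethyl-4-[2-(2-methyl-1,3-dioxolan-2-yl)ethyl]cyclohex-2-en-1-ol F10; TBSCl/imidazole gives its silyl ether F11; pyridinium tosylate in wet acetone gives 4-[(1R,4R)-4-(tert-butyldimethylsilyloxy)-2,6,6-trimethylcyclohex-2-en-1-yl]butan-2-one F12; the enol phosphate/elimination/paraformaldehyde sequence of step 14 gives 6-[(1R,4R)-4-(tert-butyldimethylsilyloxy)-2,6,6-trimethylcyclohex-2-en-1-yl]hex-2-yn-1-ol F13; NaAlH2(OCH2CH2OMe)2 then I2 gives (2Z)-6-[(1R,4R)-4-(tert-butyldimethylsilyloxy)-2,6,6-trimethylcyclohex-2-en-1-yl]-3-iodohex-2-en-1-ol F14; HF·pyridine returns to the route at 29.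

Further compounds
F1 | step 9 | 1-[(1S,4S)-4-hydroxy-1,2,2-trimethylcyclopentyl]-3-(trimethylsilyl)prop-2-yn-1-ol | C[Si](C)(C)C#CC(O)[C@@]1(C)C[C@@H](O)CC1(C)C
F2 | step 9 | (1R)-3,5,5-trimethyl-4-[(trimethylsilyl)ethynyl]cyclohex-3-en-1-ol | C[Si](C)(C)C#CC1=C(C)C[C@@H](O)CC1(C)C
F3 | step 9 | (1R)-4-ethynyl-3,5,5-trimethylcyclohex-3-en-1-ol | C#CC1=C(C)C[C@@H](O)CC1(C)C
F4 | step 9 | (1R)-4-[(E)-2-iodoethenyl]-3,5,5-trimethylcyclohex-3-en-1-ol | I/C=C/C1=C(C)C[C@@H](O)CC1(C)C
F5 | step 9 | (1R)-3,5,5-trimethyl-4-[(1E)-4-(trimethylsilyl)but-1-en-3-yn-1-yl]cyclohex-3-en-1-ol | C[Si](C)(C)C#C/C=C/C1=C(C)C[C@@H](O)CC1(C)C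
F6 | step 4 | methyl (1S)-4-hydroxy-1,2,2-trimethylcyclopentane-1-carboxylate (C4 epimers) | COC(=O)[C@@]1(C)CC(O)CC1(C)C
F7 | step 4 | (1S)-4-hydroxy-1,2,2-trimethylcyclopentane-1-carboxylic acid (C4 epimers) | OC(=O)[C@@]1(C)CC(O)CC1(C)C
F8 | step 15 | 2-methyl-2-{2-[(1R)-2,6,6-trimethylcyclohex-2-en-1-yl]ethyl}-1,3-dioxolane | CC1=CCCC(C)(C)[C@H]1CCC1(C)OCCO1
F9 | step 15 | (4R)-3,5,5-trimethyl-4-[2-(2-methyl-1,3-dioxolan-2-yl)ethyl]cyclohex-2-en-1-one | CC1=CC(=O)CC(C)(C)[C@H]1CCC1(C)OCCO1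
F10 | step 15 | (1R,4R)-3,5,5-trimethyl-4-[2-(2-methyl-1,3-dioxolan-2-yl)ethyl]cyclohex-2-en-1-ol | CC1=C[C@H](O)CC(C)(C)[C@H]1CCC1(C)OCCO1
F11 | step 15 | tert-butyldimethylsilyl ether of F10 | CC1=C[C@H](O[Si](C)(C)C(C)(C)C)CC(C)(C)[C@H]1CCC1(C)OCCO1
F12 | step 15 | 4-[(1R,4R)-4-(tert-butyldimethylsilyloxy)-2,6,6-trimethylcyclohex-2-en-1-yl]butan-2-one | CC1=C[C@H](O[Si](C)(C)C(C)(C)C)CC(C)(C)[C@H]1CCC(C)=O
F13 | step 15 | 6-[(1R,4R)-4-(tert-butyldimethylsilyloxy)-2,6,6-trimethylcyclohex-2-en-1-yl]hex-2-yn-1-ol | CC1=C[C@H](O[Si](C)(C)C(C)(C)C)CC(C)(C)[C@H]1CCC#CCO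
F14 | step 15 | (2Z)-6-[(1R,4R)-4-(tert-butyldimethylsilyloxy)-2,6,6-trimethylcyclohex-2-en-1-yl]-3-iodohex-2-en-1-ol | CC1=C[C@H](O[Si](C)(C)C(C)(C)C)CC(C)(C)[C@H]1CC/C(I)=C/CO
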